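The target is (1S,2R)-2-(4-allyl-2,6-dimethoxyphenoxy)-1-(3,4-dimethoxyphenyl)propan-1-ol, the erythro isomer (7S,8R in neolignan locants).

**Strategy**

The molecule is cut between C7, the carbinol carbon on the 3,4-dimethoxyphenyl ring (ring A), and C8, the methyl-bearing carbon on the ether oxygen of the 4-allyl-2,6-dimethoxyphenyl ring (ring B). C7 is carried as an aroyl chloride and C8 as the α-carbon of a 2-aryloxypropanoic acid. Joined first through oxygen as a mixed anhydride, the halves lose CO2 and recombine at carbon under nickel/iridium photoredox catalysis, giving the α-aryloxy ketone in one operation. The step exploits the ether oxygen on C8, which stabilises the radical left by decarboxylation. Both stereocentres are then set together by a ketoreductase reduction with dynamic kinetic resolution at the acidic C8–H.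

Key step: step 2

Remark on the chemistry: C7 is the benzylic carbinol carbon, C8 the carbon bearing the aryloxy group and the methyl group. Compounds 1, 2 and 4 are taken as commercially available. Compound 2 is used as the racemate because C8 passes through a planar radical in step 2.

**Route**

Step 1
Reactants: 1 4-allyl-2,6-dimethoxyphenol; 2 (±)-2-bromopropanoic acid
Product: 3 (±)-2-(4-allyl-2,6-dimethoxyphenoxy)propanoic acid
Conditions: NaH (2.2 equiv), THF, 0 °C to reflux; then aq. HCl
Reagents that add atoms: none
Why: Williamson ether synthesis, in which the sodium phenoxide of 1 should displace bromide from sodium 2-bromopropanoate by SN2 substitution, the usual way to 2-aryloxypropanoic acids; the product is racemic, which is immaterial because C8 is flattened in step 2.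

Step 2
Reactants: 3 (±)-2-(4-allyl-2,6-dimethoxyphenoxy)propanoic acid; 4 3,4-dimethoxybenzoyl chloride
Product: 6 (±)-2-(4-allyl-2,6-dimethoxyphenoxy)-1-(3,4-dimethoxyphenyl)propan-1-one, via mixed anhydride 5 (not isolated)
Conditions: DBU (1.1 equiv), Ir[dF(CF3)ppy]2(dtbbpy)PF6 (1 mol%), NiCl2·glyme (5 mol%), 4,4'-di-tert-butyl-2,2'-bipyridine (5 mol%), 1,4-dioxane, blue LEDs, rt
Reagents that add atoms: none
Why: The DBU carboxylate of 3 is acylated by 4 to mixed anhydride 5; bipyridine-ligated zerovalent nickel should insert into its aroyl C–O bond to give an aroyl nickel carboxylate (divalent nickel), the excited iridium photocatalyst oxidises the 2-aryloxypropanoate by one electron, CO2 is lost, the C8 radical is captured by nickel, and reductive elimination from trivalent nickel forms the C7–C8 bond, after which the reduced photocatalyst returns nickel to the zerovalent state. The closest known reaction type is the nickel/photoredox decarboxylative acyl cross-coupling of α-oxy and α-amino acids with acyl chlorides through mixed anhydrides formed in the flask (CO2 extrusion and recombination). No ring is closed. C8 is created through a planar, oxygen-stabilised radical and is therefore racemic by design; lying between the new ketone and the aryloxy group it stays epimerisable and is corrected in step 3, and C7 is not yet stereogenic. The step needs cross-selectivity and survival of the allyl group: only the aliphatic α-oxy carboxylate is oxidised and decarboxylates whereas the aroyl part can only act as the acyl partner, and the nucleophilic α-oxy radical should not add to the unactivated terminal alkene of ring B at room temperature in the absence of a hydride source.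

Step 3
Reactants: 6 (±)-2-(4-allyl-2,6-dimethoxyphenoxy)-1-(3,4-dimethoxyphenyl)propan-1-one
Product: 8 (1S,2R)-2-(4-allyl-2,6-dimethoxyphenoxy)-1-(3,4-dimethoxyphenyl)propan-1-ol (the target), via enol 7 (not isolated)
Conditions: ketoreductase (NADPH-dependent, variant picked from a screening panel for the 7S,8R product), NADP+ (cat.), iPrOH/DMSO, triethanolamine buffer pH 10, 40 °C
Reagents that add atoms: none
Why: Ketoreductase-catalysed carbonyl reduction run as a dynamic kinetic resolution, in which the enzyme should transfer the hydride of NADPH (regenerated from 2-propanol) only to the (R)-enantiomer of 6 and only to the carbonyl face that gives 7S, so that C7 and C8 are both fixed by the enzyme pocket, while the unreactive (S)-ketone is returned to the racemate at pH 10 through enol 7 because C8–H is acidified by the aroyl and aryloxy groups; a hydride-transfer enzyme leaves the allyl group untouched.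

**Compound list**

1 | 4-allyl-2,6-dimethoxyphenol | C=CCc1cc(OC)c(O)c(OC)c1 | starting material
2 | (±)-2-bromopropanoic acid | CC(Br)C(=O)O | starting material
3 | (±)-2-(4-allyl-2,6-dimethoxyphenoxy)propanoic acid | C=CCc1cc(OC)c(OC(C)C(=O)O)c(OC)c1 | intermediate
4 | 3,4-dimethoxybenzoyl chloride | COc1ccc(C(=O)Cl)cc1OC | starting material
5 | 3,4-dimethoxybenzoic 2-(4-allyl-2,6-dimethoxyphenoxy)propanoic anhydride (racemic) | C=CCc1cc(OC)c(OC(C)C(=O)OC(=O)c2ccc(OC)c(OC)c2)c(OC)c1 | intermediate (not isolated)
6 | (±)-2-(4-allyl-2,6-dimethoxyphenoxy)-1-(3,4-dimethoxyphenyl)propan-1-one | C=CCc1cc(OC)c(OC(C)C(=O)c2ccc(OC)c(OC)c2)c(OC)c1 | intermediate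
7 | 2-(4-allyl-2,6-dimethoxyphenoxy)-1-(3,4-dimethoxyphenyl)prop-1-en-1-ol (enol of 6) | C=CCc1cc(OC)c(OC(C)=C(O)c2ccc(OC)c(OC)c2)c(OC)c1 | intermediate (not isolated)
8 | (1S,2R)-2-(4-allyl-2,6-dimethoxyphenoxy)-1-(3,4-dimethoxyphenyl)propan-1-ol | C=CCc1cc(OC)c(O[C@H](C)[C@@H](O)c2ccc(OC)c(OC)c2)c(OC)c1 | target

**Count**

Total steps: 3. Longest linear sequence: 3 steps (1 → 3 → 6 → 8).

**Steps most likely to fail, with fallbacks**

Step 3. Epimerisation at C8 may be slower than reduction, or the enzyme may discriminate poorly between the two C8 epimers, so that threo material leaks through; activity may also be low because the carbonyl is flanked by two bulky groups. The fallback sets out from 6 and comes back at 8. Asymmetric transfer hydrogenation of 6 with RuCl(p-cymene)[(S,S)-TsDPEN] and HCO2H/DBU in DMF at 40 °C, again with epimerisation at C8, should set 7R by catalyst control and, by the Felkin–Anh preference of a non-chelating hydride donor, consume the 8R ketone faster. This should give (1R,2R)-2-(4-allyl-2,6-dimethoxyphenoxy)-1-(3,4-dimethoxyphenyl)propan-1-ol F1, the threo isomer. Mitsunobu inversion at C7 with 4-nitrobenzoic acid, PPh3 and DIAD in THF at 0 °C should give (1S,2R)-2-(4-allyl-2,6-dimethoxyphenoxy)-1-(3,4-dimethoxyphenyl)propyl 4-nitrobenzoate F2. Methanolysis with K2CO3 in MeOH at rt then releases 8.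

Step 2. The mixed anhydride may scramble to the symmetric anhydrides, nickel may insert on the aliphatic acyl side, the C8 radical may dimerise or be reduced before nickel captures it, and a nickel hydride may move the allyl double bond into conjugation. The fallback sets out from 3 (with 4) and comes back at 6 by a polar route. Double deprotonation of 3 with LDA (2.2 equiv) in THF at −78 to −20 °C should give the enediolate, which is acylated at C8 by 4 at −78 °C. Work-up with aq. HCl should give 2-(4-allyl-2,6-dimethoxyphenoxy)-3-(3,4-dimethoxyphenyl)-2-methyl-3-oxopropanoic acid F3, a β-keto acid that should lose CO2 on gentle warming to give 6.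

Step 1. Substitution at the secondary carbon next to a carboxylate by the hindered 2,6-dimethoxyphenoxide may be slow, and elimination to acrylate may take over. The fallback sets out from 1 and comes back at 3. Mitsunobu etherification of 1 with ethyl (±)-lactate (CCOC(=O)C(C)O), PPh3 and DIAD in THF at 0 °C to rt should give ethyl (±)-2-(4-allyl-2,6-dimethoxyphenoxy)propanoate F4. Saponification with LiOH in THF/H2O at rt and acidification with aq. HCl then gives 3.

**Further compounds**

F1 | step 3 | (1R,2R)-2-(4-allyl-2,6-dimethoxyphenoxy)-1-(3,4-dimethoxyphenyl)propan-1-ol | C=CCc1cc(OC)c(O[C@H](C)[C@H](O)c2ccc(OC)c(OC)c2)c(OC)c1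
F2 | step 3 | (1S,2R)-2-(4-allyl-2,6-dimethoxyphenoxy)-1-(3,4-dimethoxyphenyl)propyl 4-nitrobenzoate | C=CCc1cc(OC)c(O[C@H](C)[C@@H](OC(=O)c3ccc(cc3)[N+](=O)[O-])c2ccc(OC)c(OC)c2)c(OC)c1
F3 | step 2 | 2-(4-allyl-2,6-dimethoxyphenoxy)-3-(3,4-dimethoxyphenyl)-2-methyl-3-oxopropanoic acid (racemic) | C=CCc1cc(OC)c(OC(C)(C(=O)O)C(=O)c2ccc(OC)c(OC)c2)c(OC)c1
F4 | step 1 | ethyl (±)-2-(4-allyl-2,6-dimethoxyphenoxy)propanoate | C=CCc1cc(OC)c(OC(C)C(=O)OCC)c(OC)c1
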